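The reading comes at 1.5 h, so the question for each flask is whether starting material is still present at that moment to feed target.

in all of them: starting material 27 mM
- dawn: partner 20 mM; free catalyst 0.050 mM; run made earlier
- amber: partner 29.7 mM; free catalyst 0.050 mM; time 1.5 h
- red: partner 29.7 mM; free catalyst 0.15 mM; time 1.5 h
- blue: partner 29.7 mM; free catalyst 0.40 mM; time 1.5 h

- dawn (time / min: target / %, starting material / %): 4.00: 1.5, 97.9; 10.0: 1.5, 97.8; 20.0: 6.5, 92.1; 30.0: 9.5, 91.1; 40.0: 11.0, 87.1; 50.0: 12.5, 84.8

(each reading ± 1 percentage point)

- the analysis behind the earlier runs scatters by 1 percentage point, standard deviation
- "hardly changes" means that all values lie within two and a half points (for a concentration: within two and a half percent of the largest)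
- no earlier run changes the charge of free catalyst; that part of a forecast is a guess

- amount of target at the end, in percent of the starting material charged for amber, red, blue, in this order
- how that number moves from the first to the last of them (falls, then rises / hardly changes / rises, then falls / falls all the way / rises all the way)

The reckoning starts from the last row of the dawn table. By 50.0 min, starting material has lost 15.2 % of its charge while target stands at 12.5 %. That leaves a gap of 2.7 percentage points against a scatter of 1 point per reading, so a side loss is possible but poorly measured.

Partner was not read at dawn. The reckoning here assumes that each starting material lost takes one partner, which leaves 79.5 % of the partner charge at 50.0 min. It also assumes that catalyst waits in one loaded form (a resting state), since starting material stands far above it. Partner then falls pseudo-first-order, and its fraction left is exp(−r·(catalyst charge/dawn charge)·time). Here r, the partner clock, is read from that row as 0.276 /h. Scaling it with catalyst is a guess, because no earlier run changes that charge.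

Starting material is the limiting reagent. It falls under 2.00 % of its charge when the partner fraction reaches 10.9 %. The clock puts that moment at 1.00 h in blue, before the reading, and at 2.68 h in red, after it. On this estimate blue spends its last 0.500 h with under 2.00 % of its starting material left to feed target, so a side loss of target, if there is one, stands against little new target. This reckoning expects a rise from amber to red and leaves open whether blue falls below red.

The forecast gives 28 %, 50 % and 66 %, a row that rises all the way, with the comment “I expect a rise all the way, flattening at the top.”

The flasks give 23.3 %, 36.1 % and 28.9 %: the row rises, then falls.

    target + released group → side product (k = 0.0280 /M/s)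
    partner + catalyst intermediate A ⇌ catalyst intermediate B (K = 9.20 /M, k = 49.0 /M/s)
    catalyst intermediate C → free catalyst + target (k = 0.670 /s)
    catalyst intermediate B ⇌ released group + catalyst intermediate C (K = 0.870 M, k = 0.200 /s)
    starting material + free catalyst → catalyst intermediate A (k = 140 /M/s)

Blue falls under 2.00 % of its starting material at 0.968 h, against 1.00 h on the clock and before the reading, and between 0.750 h and 1.50 h its target goes from 50.4 % to 28.9 % while side product goes from 37.4 % to 71.1 %. Red at 1.5 h holds 31 % of its partner, against 28.9 % on the clock, with 23.4 % of its starting material left and target at 36.1 %.

The runs were generated by integration with constants of no real substance, noise included.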